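# Total synthesis of CNP0298885.1 by an isopulegol-type carbonyl-ene closure

Atom labels are terpenoid numbers: ring carbons C5–C10; C10 carries the C14 methyl and the C1=C2 vinyl group; C5 carries C4 with the C3 methylene and the C15 hydroxymethyl; the lactone is C7–C11(=C13)–C12(=O)–O–C8. Compound numbers are those of the steps below.

## The problem

The target is an elemane-type lactone: a single cyclohexane whose six ring carbons C5–C10 are all stereogenic ((5S,6R,7S,8S,9R,10S)), fused cis at C7/C8 to an α-methylene-γ-butyrolactone with the ring oxygen on C8. Around the ring sit a quaternary C10 (methyl and vinyl), C5 with the C4(=C3)C15–OH unit, a free hydroxyl at C6 and an isobutyrate at C9. In the chair only the C10 methyl and O8 are axial. C9 and C10 are neighbours and can be set together in an open chain. The α-oxygen on C9 can then direct C8, and aldol geometry fixes C7 relative to C8. That leaves C5 and C6 for the ring closure, where the four existing centres choose the chair. The molecule will not tolerate rough handling: the exocyclic methylene lactone is a Michael acceptor, the lactone can migrate from O8 to a free O6, an ester on O9 can shift to a free O8, and every open-chain intermediate with a carbonyl at C6 is a β-acyloxy carbonyl compound that eliminates with base. The 1,5-diene C2=C1–C10–C5–C4=C3 also argues against prolonged heating. The enabling feature is the C6 carbinol trans to C5 with its propen-2-yl-type substituent: O–C6–C5–C4=C3 is a homoallylic alcohol, the retron of a carbonyl-ene reaction between a C6 aldehyde and a C5=C4 alkene with the transferable hydrogen on C3. The tether C6–C7–C8–C9–C10–C5 has the length of the citronellal-to-isopulegol closure.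

## Retrosynthesis

**Endgame (29 ⇐ 28 ⇐ 24 ⇐ 23).** The last bonds cut are C11=C13 and the two O–Si bonds. The methylene lactone is the most reactive group and is therefore made after every organometallic, Lewis-acid and reduction step, by Mannich methylenation of the saturated lactone 24. Carrying the methylene through the ring closure is not possible here, because the ring-closure precursor is a β-acyloxy aldehyde that cannot see an enolising base. The C6 hydroxyl of 23 is silylated (24) so that no alkoxide can attack C12. The forward reaction must enolise the lactone CH2 beside the isobutyrate methine.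

**Key disconnection (23 ⇐ 22).** Cutting C5–C6 opens the cyclohexane and removes two stereocentres. The precursor is the open-chain cis-lactone aldehyde 22 with a (Z)-C5=C4 alkene, the C9 ester already in place and C15 as a silyl ether. The neighbouring cuts (C6–C7 or C7–C8) would require C5 to be carried as a preformed, epimerisable centre next to a carbonyl; here C5 is created. The forward reaction must choose one chair, take the hydrogen from C3 and not C15, and leave the vinyl group, lactone and ester alone.

**Lactone aldehyde (22 ⇐ 21 ⇐ 20 ⇐ 15 + 18).** C7–C8 and O8–C12 are cut. The four carbons C6, C7, C11 and C12 come in one piece from the succinic half-thioester 18. Its boron enolate 19 adds to aldehyde 15; an anti aldol corresponds to the cis lactone, and Cornforth/Felkin addition gives the C8/C9 relationship. The thioester is the C6 aldehyde in latent form and can be unmasked under neutral conditions. The isobutyrate must be on O9 before this stage: once the lactone is closed, a free C9 hydroxyl would sit cis to the C6 acyl group and close a second lactone.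

**C9–C10 (15 ⇐ 13 ⇐ 12 ⇐ 10 + 11).** The bond between the carbinol carbon and the quaternary carbon is an allylboration retron; the vinyl group is the transposed allyl unit. The aldehyde partner is the glyceraldehyde acetonide 11, which acts as a chiral glyoxal equivalent. Its dioxolane carbon becomes C8, its stereocentre biases the face of addition and makes any minor isomer a separable diastereomer, and it is excised after acylation (13 to 15). An achiral glyoxylate with a chiral catalyst would be one operation shorter on paper but would rest on catalyst control alone. The forward reaction needs the boronate 10 with defined geometry at both alkenes.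

**Dienylboronate (10 ⇐ 7 ⇐ 5 ⇐ 4 ⇐ 3 ⇐ 1).** Four bonds are cut: C1–C2 (boron homologation), C10–C14 (carboalumination), C5–C10 (ethynylation) and C3–C4 (carbomagnesiation). Both alkene geometries come from stereospecific carbometalations of alkynes. The Z geometry at C5=C4 comes from anti addition to the alkoxide of 1; the E geometry at C1=C10 comes from syn addition to enyne 5. Everything starts from three-carbon and two-carbon commodity reagents.

## Roads not taken

**Alternative 1:** Here the ring is bought, and C4–C5 and C1–C10 are cut. A copper-mediated conjugate addition of the C3–C4–C15 alkenyl unit to the 4-silyloxy-2-methylcyclohexenone A2 is followed by trapping of the enolate with a one-carbon electrophile. This gives A1 with C5, C6 and C10 set.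
- Merits: it is a convergent three-component coupling. The trans relationships come from well-known biases (addition anti to the silyloxy group, alkylation anti to the new C5 substituent). For C5/C6/C10 it is at least as reliable as the chair-controlled closure chosen here, and it needs no delicate aldehyde.
- Weak points: A1 has bare methylenes at C7 and C8 and a ketone at C9. The lactone carbons, O8, the C9 ester and three more stereocentres must then be introduced on the ring, with C7 remote from the only activating group. The C1 hydroxymethyl must also be turned into the vinyl group at a neopentyl position.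
- Comparison: the chosen plan builds C7–C10 and the lactone by two open-chain additions (steps 6 and 10) before the ring exists, and lets the ring closure supply C5 and C6.

**Alternative 2:** C7–C8 and O8–C12 are cut. A divalent chromium reductant converts the allylic bromide of the open-chain formyl 2-(bromomethyl)enoate A4 into an allylchromium species. This attacks the C8 aldehyde through C7, and the alkoxide closes the lactone, giving A3, the 6,15-bis-silyl ether of the target.
- Merits: ring, lactone and exocyclic methylene arise in one step, and no enolate chemistry is needed beside the isobutyrate. After the key step it is clearly shorter than the chosen plan (one deprotection against steps 14–16).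
- Weak points: A4 must already carry C5, C6, C9 and C10 in an open chain, including the C5/C6 pair next to the quaternary carbon. The C7/C8 and C8/C9 relationships depend on an allylmetal whose geometry can equilibrate. The α-acyloxy aldehyde and the bromomethyl enoate must coexist.
- Comparison: the chosen plan offers a precursor (22) reached by stereochemically predictable additions, creation of C5/C6 instead of transport, and a ring closure that is an isomerisation without a stoichiometric metal reductant.

**Alternative 3:** C6–C7 is cut. A divalent samarium reductant turns the C6 aldehyde of A6 into a ketyl that adds to C7 of the tethered α-(phenylthiomethyl)butenolide. Loss of thiolate leaves the methylene, giving A5, the 15-silyl ether of the target.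
- Merits: it closes the same ring, delivers the methylene lactone directly and is one step from the target, so it is better than the chosen plan in the endgame.
- Weak points: in A6 the aldehyde sits on C5, a stereocentre that also carries the C4=C3 alkene, so epimerisation and conjugation threaten more than in 22. The product A5 is itself reducible by the reagent. C6/C7 selectivity rests on the folding of a flexible chain. A6 again needs C5, C9 and C10 set in an open chain.
- Comparison: the chosen plan creates C5 instead of carrying it α to an aldehyde, and introduces the methylene only when no reductant or base-labile carbonyl remains.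

Key step: step 13

## The route

Remark: metal alkoxides that are only protonated on work-up are not numbered separately.
Remark: (S)-2,2-dimethyl-1,3-dioxolane-4-carbaldehyde (11) is taken as a purchasable compound, distilled before use.

Step 1
Reactants: 1 prop-2-yn-1-ol
Product: 3 (Z)-3-iodo-2-methylprop-2-en-1-ol, via alkenylmagnesium alkoxide 2 (not isolated)
Conditions: MeMgBr (2.5 equiv), CuI (10 mol %), THF/Et2O, −10 °C → rt; then I2, −78 → 0 °C
Reagents that add atoms: methylmagnesium bromide, C[Mg]Br; iodine, II
Why: Copper-catalysed carbomagnesiation of the propargylic alkoxide (Duboudin reaction) places methyl on the internal carbon and magnesium on the terminal carbon cis to the chelating alkoxide (anti addition); iodinolysis with retention gives the Z iodide, which fixes the later C5=C4 geometry.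

Step 2
Reactants: 3 (Z)-3-iodo-2-methylprop-2-en-1-ol
Product: 4 (Z)-tert-butyl[(3-iodo-2-methylprop-2-en-1-yl)oxy]diphenylsilane
Conditions: t-BuPh2SiCl, imidazole, CH2Cl2, 0 °C → rt
Reagents that add atoms: tert-butyl(chloro)diphenylsilane, CC(C)(C)[Si](Cl)(c1ccccc1)c1ccccc1
Why: Standard silylation of a primary alcohol; the diphenyl-tert-butylsilyl ether is chosen over the dimethyl analogue because it must survive the acidic glycol cleavage of step 8 and does not bind the aluminium Lewis acid of step 13.

Step 3
Reactants: 4 (Z)-tert-butyl[(3-iodo-2-methylprop-2-en-1-yl)oxy]diphenylsilane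
Product: 5 (Z)-tert-butyl[(2-methylpent-2-en-4-yn-1-yl)oxy]diphenylsilane
Conditions: HC≡CMgBr, ZnBr2, THF, 0 °C; then 4, Pd(PPh3)4 (5 mol %), THF, rt
Reagents that add atoms: ethynylmagnesium bromide, C#C[Mg]Br
Why: Negishi coupling of an ethynylzinc halide with an alkenyl iodide gives the terminal enyne directly with retention of the Z geometry; no silyl-alkyne detour is needed.

Step 4
Reactants: 5 (Z)-tert-butyl[(2-methylpent-2-en-4-yn-1-yl)oxy]diphenylsilane
Product: 7 tert-butyl{[(2Z,4E)-5-iodo-2,4-dimethylpenta-2,4-dien-1-yl]oxy}diphenylsilane, via dienyldimethylalane 6 (not isolated)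
Conditions: Me3Al (2.5 equiv), Cp2ZrCl2 (0.25 equiv), CH2Cl2, 0 °C → rt; then I2, THF, −30 → 0 °C
Reagents that add atoms: trimethylaluminium, C[Al](C)C; iodine, II
Why: Zirconium-catalysed syn carboalumination (Negishi) of the terminal alkyne puts methyl on the internal carbon (C10) and aluminium on the terminal carbon; iodinolysis with retention leaves iodine cis to the new methyl, and the existing Z alkene and silyl ether are inert.

Step 5
Reactants: 7 tert-butyl{[(2Z,4E)-5-iodo-2,4-dimethylpenta-2,4-dien-1-yl]oxy}diphenylsilane
Product: 10 2-[(2E,4Z)-6-(tert-butyldiphenylsilyloxy)-3,5-dimethylhexa-2,4-dien-1-yl]-4,4,5,5-tetramethyl-1,3,2-dioxaborolane, via dienyllithium 8 (not isolated), via lithium chloromethylborate 9 (not isolated)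
Conditions: t-BuLi (2.1 equiv), Et2O, −78 °C; ClCH2Bpin, −78 °C → rt
Reagents that add atoms: 2-(chloromethyl)-4,4,5,5-tetramethyl-1,3,2-dioxaborolane, ClCB1OC(C)(C)C(C)(C)O1
Why: Iodine–lithium exchange proceeds with retention, the alkenyllithium adds to boron, and the ate complex undergoes a 1,2-metallate shift with loss of chloride (Matteson-type homologation of an alkenyl group); the allylboronate therefore has CH2B cis to the C14 methyl and trans to the dienyl arm, and pinacol allylboronates do not undergo allylic boron shifts at room temperature.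

Step 6
Reactants: 10 the (2E,4Z)-dienylmethyl pinacol boronate; 11 (S)-2,2-dimethyl-1,3-dioxolane-4-carbaldehyde
Product: 12 (1R,2S,3Z)-5-(tert-butyldiphenylsilyloxy)-1-[(4S)-2,2-dimethyl-1,3-dioxolan-4-yl]-2-ethenyl-2,4-dimethylpent-3-en-1-ol
Conditions: 11 (2 equiv), toluene, 4 Å MS, rt, 48 h; aq. NaHCO3
Reagents that add atoms: none
Why: Allylboration through a Zimmerman–Traxler chair with the dioxolanyl group equatorial: the γ-substituent trans to CH2B (the alkenyl arm) ends anti to the new hydroxyl and the cis methyl syn, which is the C9/C10 relationship of the target and creates the vinyl group. The face of the aldehyde is chosen by the Felkin/Cornforth preference of the α-alkoxy aldehyde, which is reinforced by a cis γ-substituent, so the new C–O is anti to the dioxolane oxygen and C9 is R; any minor isomer is a diastereomer and is removed by chromatography.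

Step 7
Reactants: 12 the C9 alcohol
Product: 13 the C9 2-methylpropanoate of 12 (acetonide and silyl ether unchanged)
Conditions: i-PrCOCl, pyridine, DMAP (cat.), CH2Cl2, 0 °C → rt
Reagents that add atoms: 2-methylpropanoyl chloride, CC(C)C(Cl)=O
Why: Nucleophile-catalysed acylation of a hindered secondary alcohol; the ester of the target is installed here because O9 can no longer be acylated safely once the C6 acyl group and the lactone are present.

Step 8
Reactants: 13 the isobutyrate acetonide
Product: 15 (2R,3S,4Z)-6-(tert-butyldiphenylsilyloxy)-3-ethenyl-3,5-dimethyl-1-oxohex-4-en-2-yl 2-methylpropanoate (the C8 aldehyde), via terminal diol 14 (not isolated)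
Conditions: H5IO6 (1.5 equiv), EtOAc, 0 °C → rt
Reagents that add atoms: none
Why: Periodic acid in ethyl acetate hydrolyses a terminal isopropylidene acetal and cleaves the glycol in the same flask, so the diol never accumulates next to the ester and acyl shift has no time to occur; the auxiliary stereocentre becomes the C8 formyl carbon, and alkenes, ester and the diphenyl-tert-butylsilyl ether are inert.

Step 9
Reactants: 16 methyl 4-chloro-4-oxobutanoate; 17 benzenethiol
Product: 18 S-phenyl 4-methoxy-4-oxobutanethioate
Conditions: pyridine, CH2Cl2, 0 °C → rt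
Reagents that add atoms: none
Why: Simple acylation of a thiol by an acid chloride; it differentiates the two ends of the succinate as thioester (C6) and oxoester (C12).

Step 10
Reactants: 18 S-phenyl 4-methoxy-4-oxobutanethioate; 15 the C8 aldehyde
Product: 20 anti,anti aldol adduct (methyl ester at C12, S-phenyl thioester at C6, free C8 hydroxyl, C9 isobutyrate), via dicyclohexylboron enolate 19 (not isolated)
Conditions: 18 (1.5 equiv), (c-C6H11)2BCl, Et3N, Et2O, 0 °C; then 15, −78 → −20 °C; MeOH, pH 7 buffer, H2O2, 0 °C
Reagents that add atoms: none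
Why: The dialkylchloroborane/amine pair enolises the thioester but not the oxoester and gives the E(O) enol borinate, which reacts through a closed chair to the 7,8-anti aldol (Brown/Masamune anti-selective thioester boron aldol). With an E enolate and an α-oxygenated aldehyde the Cornforth/polar Felkin–Anh transition state places the C9–O bond away from the carbonyl and the quaternary C10 away from the nucleophile, so the new C8–O is anti to O9.

Step 11
Reactants: 20 the aldol adduct
Product: 21 cis-4,5-disubstituted γ-lactone S-phenyl thioester (O8–C12 closed; C6 thioester on C7 cis to the C9 side chain on C8)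
Conditions: pyridinium p-toluenesulfonate (cat.), toluene, 50 °C
Reagents that add atoms: none
Why: Acid-catalysed 5-exo lactonisation of the γ-hydroxy methyl ester; the anti aldol geometry translates into the cis lactone, and the absence of base avoids loss of O8 from C8 by elimination toward the acidic C7 position.

Step 12
Reactants: 21 the lactone thioester
Product: 22 cis-lactone aldehyde (C6 formyl on C7; C9 isobutyrate; (Z)-C5=C4; C15 silyl ether)
Conditions: Et3SiH (3 equiv), Pd/CaCO3 (Pb(OAc)2-poisoned, 10 mol %), acetone, rt; filtered and used at once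
Reagents that add atoms: none
Why: Fukuyama reduction: zerovalent palladium inserts into the acyl–sulfur bond, the silane delivers hydride and the aldehyde is released under neutral conditions, which the β-acyloxy aldehyde requires. The poisoned catalyst leaves the vinyl and trisubstituted alkenes untouched, and lactone and isobutyrate do not react.

Step 13
Reactants: 22 the cis-lactone aldehyde
Product: 23 cyclised 6-hydroxy lactone (cyclohexane C5–C10 closed; C4=C3 methylene; equatorial C6 hydroxyl trans to C5; saturated cis-fused lactone; C9 isobutyrate; C15 silyl ether)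
Conditions: Me2AlCl (2.5 equiv), CH2Cl2, −78 → −40 °C; pH 7 buffer, aq. potassium sodium tartrate
Reagents that add atoms: none
Why: Me2AlCl binds the aldehyde oxygen, C5 of the (Z)-trisubstituted alkene attacks C6 while positive charge builds at tertiary C4, and a hydrogen of the C3 methyl passes to the aluminium-bound oxygen through a six-centre array; the complexed alcohol then loses methane to a neutral aluminium alkoxide, so no proton source remains. The closest known reaction is the Lewis-acid cyclisation of 6-enals to trans-2-(propen-2-yl)cyclohexanols, as in citronellal to isopulegol. The cyclohexane closes by C5–C6 bond formation through a chair, an exo attack on the carbonyl that leaves C4 exocyclic. C5 is set by the chair in which the cis-lactone holds C11 equatorial and O8 axial, the C9 ester is equatorial and the C10 methyl axial, so the alkene is attacked on the face that leaves C4 equatorial. C6 is set by the aluminium-bound oxygen taking the equatorial site anti to the C5–C10 bond, which gives the trans C5/C6 pair. The step needs face selectivity: the flipped chair would put the vinyl group, the C9 ester and C11 axial and is disfavoured. It also needs hydrogen transfer from C3 rather than C15: the Z geometry places the C3 methyl trans to C10, beneath the equatorial oxygen, while the silyloxymethyl group points away. Finally it needs chemoselectivity: the vinyl group has no allylic hydrogen and would give a primary cation, and the lactone and ester carbonyls only bind Lewis acid, which the excess covers.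

Step 14
Reactants: 23 the cyclised 6-hydroxy lactone
Product: 24 the 6-O-triethylsilyl ether of 23
Conditions: Et3SiOSO2CF3, 2,6-lutidine, CH2Cl2, −78 → 0 °C
Reagents that add atoms: triethylsilyl trifluoromethanesulfonate, CC[Si](CC)(CC)OS(=O)(=O)C(F)(F)F
Why: Silylation of a hindered equatorial secondary alcohol with a silyl triflate and a non-nucleophilic base; it removes the hydroxyl that could, as an alkoxide, attack C12 and move the lactone from O8 to O6 in the next step.

Step 15
Reactants: 24 the 6-O-triethylsilyl ether
Product: 28 the α-methylene lactone as its 6-O-triethylsilyl 15-O-tert-butyldiphenylsilyl bis-ether, via lithium lactone enolate 25 (not isolated), via Mannich base 26 (not isolated), via trimethylammonium iodide 27 (not isolated)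
Conditions: LiN(SiMe3)2 (1.2 equiv), THF, −78 °C; CH2=NMe2+ I−, −78 → 0 °C; MeI, CH2Cl2, rt; aq. NaHCO3, rt
Reagents that add atoms: dimethylmethyleneiminium iodide, C=[N+](C)C.[I-]
Why: Kinetic deprotonation takes the lactone CH2 at C11 (more acidic and far less hindered than the isobutyrate methine); the enolate is aminomethylated (Mannich reaction), and quaternisation followed by mild base eliminates trimethylamine to give the exocyclic alkene. The C11 configuration of the intermediates is irrelevant, and the 1,3-diequatorial placement of C11 and O9 keeps the enolate from reaching the ester carbonyl.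

Step 16
Reactants: 28 the bis-silyl ether
Product: 29 CNP0298885.1
Conditions: HF·pyridine, pyridine, THF, 0 °C → rt
Reagents that add atoms: none
Why: Fluoride-mediated cleavage of both silyl ethers in a buffered acidic medium; no alkoxide is formed, so neither lactone migration to O6 nor conjugate addition to the methylene lactone is expected, and the isobutyrate is stable.

## Compound list

1 | prop-2-yn-1-ol | C#CCO | starting material
2 | bromomagnesium (Z)-3-(bromomagnesio)-2-methylprop-2-en-1-olate | Br[Mg]/C=C(/C)CO[Mg]Br | intermediate
3 | (Z)-3-iodo-2-methylprop-2-en-1-ol | I/C=C(/C)CO | intermediate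
4 | (Z)-tert-butyl[(3-iodo-2-methylprop-2-en-1-yl)oxy]diphenylsilane | I/C=C(/C)CO[Si](c1ccccc1)(c1ccccc1)C(C)(C)C | intermediate
5 | (Z)-tert-butyl[(2-methylpent-2-en-4-yn-1-yl)oxy]diphenylsilane | C#C/C=C(/C)CO[Si](c1ccccc1)(c1ccccc1)C(C)(C)C | intermediate
6 | [(1E,3Z)-5-(tert-butyldiphenylsilyloxy)-2,4-dimethylpenta-1,3-dien-1-yl]dimethylalane | C[Al](C)/C=C(\C)/C=C(/C)CO[Si](c1ccccc1)(c1ccccc1)C(C)(C)C | intermediate
7 | tert-butyl{[(2Z,4E)-5-iodo-2,4-dimethylpenta-2,4-dien-1-yl]oxy}diphenylsilane | I/C=C(\C)/C=C(/C)CO[Si](c1ccccc1)(c1ccccc1)C(C)(C)C | intermediate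
8 | [(1E,3Z)-5-(tert-butyldiphenylsilyloxy)-2,4-dimethylpenta-1,3-dien-1-yl]lithium | [Li]/C=C(\C)/C=C(/C)CO[Si](c1ccccc1)(c1ccccc1)C(C)(C)C | intermediate
9 | lithium (chloromethyl)[(1E,3Z)-dienyl]pinacolatoborate | [Li+].ClC[B-]1(/C=C(\C)/C=C(/C)CO[Si](c2ccccc2)(c2ccccc2)C(C)(C)C)OC(C)(C)C(C)(C)O1 | intermediate
10 | 2-[(2E,4Z)-6-(tert-butyldiphenylsilyloxy)-3,5-dimethylhexa-2,4-dien-1-yl]-4,4,5,5-tetramethyl-1,3,2-dioxaborolane | CC1(C)OB(C/C=C(\C)/C=C(/C)CO[Si](c2ccccc2)(c2ccccc2)C(C)(C)C)OC1(C)C | intermediate
11 | (S)-2,2-dimethyl-1,3-dioxolane-4-carbaldehyde | O=C[C@@H]1COC(C)(C)O1 | starting material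
12 | (1R,2S,3Z)-5-(tert-butyldiphenylsilyloxy)-1-[(4S)-2,2-dimethyl-1,3-dioxolan-4-yl]-2-ethenyl-2,4-dimethylpent-3-en-1-ol | CC1(C)OC[C@H](O1)[C@H](O)[C@@](C)(C=C)/C=C(/C)CO[Si](c1ccccc1)(c1ccccc1)C(C)(C)C | intermediate
13 | C9 2-methylpropanoate of 12 | CC1(C)OC[C@H](O1)[C@H](OC(=O)C(C)C)[C@@](C)(C=C)/C=C(/C)CO[Si](c1ccccc1)(c1ccccc1)C(C)(C)C | intermediate
14 | terminal 1,2-diol from 13 (acetonide removed) | OC[C@H](O)[C@H](OC(=O)C(C)C)[C@@](C)(C=C)/C=C(/C)CO[Si](c1ccccc1)(c1ccccc1)C(C)(C)C | intermediate
15 | (2R,3S,4Z)-6-(tert-butyldiphenylsilyloxy)-3-ethenyl-3,5-dimethyl-1-oxohex-4-en-2-yl 2-methylpropanoate | O=C[C@H](OC(=O)C(C)C)[C@@](C)(C=C)/C=C(/C)CO[Si](c1ccccc1)(c1ccccc1)C(C)(C)C | intermediate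
16 | methyl 4-chloro-4-oxobutanoate | COC(=O)CCC(Cl)=O | starting material
17 | benzenethiol | Sc1ccccc1 | starting material
18 | S-phenyl 4-methoxy-4-oxobutanethioate | COC(=O)CCC(=O)Sc1ccccc1 | intermediate
19 | dicyclohexylboron E(O)-enolate of 18 (CH2CO2Me trans to OB) | COC(=O)C/C=C(/OB(C1CCCCC1)C1CCCCC1)Sc1ccccc1 | intermediate
20 | anti,anti aldol adduct: methyl ester (C12), S-phenyl thioester (C6), C8 hydroxyl, C9 isobutyrate | COC(=O)C[C@@H](C(=O)Sc1ccccc1)[C@H](O)[C@H](OC(=O)C(C)C)[C@@](C)(C=C)/C=C(/C)CO[Si](c1ccccc1)(c1ccccc1)C(C)(C)C | intermediate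
21 | cis-lactone S-phenyl thioester | O=C(Sc1ccccc1)[C@@H]1CC(=O)O[C@@H]1[C@H](OC(=O)C(C)C)[C@@](C)(C=C)/C=C(/C)CO[Si](c1ccccc1)(c1ccccc1)C(C)(C)C | intermediate
22 | cis-lactone aldehyde, precursor of the key step | O=C[C@@H]1CC(=O)O[C@@H]1[C@H](OC(=O)C(C)C)[C@@](C)(C=C)/C=C(/C)CO[Si](c1ccccc1)(c1ccccc1)C(C)(C)C | intermediate
23 | cyclised 6-hydroxy lactone, product of the key step | C=C[C@@]1(C)[C@H](C(=C)CO[Si](c2ccccc2)(c2ccccc2)C(C)(C)C)[C@@H](O)[C@@H]2CC(=O)O[C@@H]2[C@@H]1OC(=O)C(C)C | intermediate
24 | 6-O-triethylsilyl ether of 23 | C=C[C@@]1(C)[C@H](C(=C)CO[Si](c2ccccc2)(c2ccccc2)C(C)(C)C)[C@@H](O[Si](CC)(CC)CC)[C@@H]2CC(=O)O[C@@H]2[C@@H]1OC(=O)C(C)C | intermediate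
25 | lithium enolate of lactone 24 (C11=C12–OLi) | C=C[C@@]1(C)[C@H](C(=C)CO[Si](c2ccccc2)(c2ccccc2)C(C)(C)C)[C@@H](O[Si](CC)(CC)CC)[C@@H]2C=C(O[Li])O[C@@H]2[C@@H]1OC(=O)C(C)C | intermediate
26 | 11-(dimethylaminomethyl) lactone (C11 epimers) | C=C[C@@]1(C)[C@H](C(=C)CO[Si](c2ccccc2)(c2ccccc2)C(C)(C)C)[C@@H](O[Si](CC)(CC)CC)[C@@H]2C(CN(C)C)C(=O)O[C@@H]2[C@@H]1OC(=O)C(C)C | intermediate
27 | 11-(trimethylammoniomethyl) lactone iodide (C11 epimers) | C=C[C@@]1(C)[C@H](C(=C)CO[Si](c2ccccc2)(c2ccccc2)C(C)(C)C)[C@@H](O[Si](CC)(CC)CC)[C@@H]2C(C[N+](C)(C)C)C(=O)O[C@@H]2[C@@H]1OC(=O)C(C)C.[I-] | intermediate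
28 | 6-O-triethylsilyl 15-O-tert-butyldiphenylsilyl ether of the target | C=C[C@@]1(C)[C@H](C(=C)CO[Si](c2ccccc2)(c2ccccc2)C(C)(C)C)[C@@H](O[Si](CC)(CC)CC)[C@@H]2C(=C)C(=O)O[C@@H]2[C@@H]1OC(=O)C(C)C | intermediate
29 | CNP0298885.1, (5S,6R,7S,8S,9R,10S) in terpenoid numbering | C=C[C@@]1(C)[C@H](C(=C)CO)[C@@H](O)[C@@H]2C(=C)C(=O)O[C@@H]2[C@@H]1OC(=O)C(C)C | target

## Step count and risk

Total: 16 steps. Longest linear sequence: 15 steps (steps 1–8 and 10–16, from 1 to 29); step 9 is a one-step side branch.

**Step 13 (key step).** The most likely failure is erosion of chair control, that is closure with the aluminium-bound oxygen axial or through a boat, so that the C6 hydroxyl forms cis to C5. The second danger is loss of the lactone oxygen from C8 by elimination in the β-acyloxy aldehyde before the ring closes.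

**Step 10.** The likely failure is weak facial selectivity at C8, because the directing α-substituent is an acyloxy group and not an ether, or incomplete formation of the E(O) enolate, which leaks into the syn aldol. Fallback, from 12 back to 24: O9 is carried as an ether through the aldol and the ring closure and exchanged for the ester only when C6 is a protected carbinol. The exchange cannot be made earlier, because a free C9 hydroxyl cis to the C6 acyl group would close a second lactone.
- NaH, 4-methoxybenzyl chloride and Bu4NI in DMF convert 12 into the 4-methoxybenzyl ether F1.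
- H5IO6 gives the α-(4-methoxybenzyloxy) aldehyde F2.
- Enolate 19 gives the aldol adduct F3.
- Pyridinium p-toluenesulfonate closes the lactone thioester F4.
- Et3SiH over poisoned Pd/CaCO3 gives the lactone aldehyde F5.
- Me2AlCl cyclises it to the 9-O-(4-methoxybenzyl) cyclohexanol F6.
- Et3SiOSO2CF3 gives its 6-O-triethylsilyl ether F7.
- DDQ in CH2Cl2/pH 7 buffer frees the C9 alcohol F8.
- i-PrCOCl, DMAP and pyridine convert F8 into 24.

**Step 11.** The likely failure is migration of the isobutyryl group from O9 to the free O8, after which O9 can capture the C6 thioester, in competition with the wanted lactonisation. Fallback, from 15 back to 21: lactonisation is made faster than acyl shift by using an activated acyl group at C12 and no acid step. S,S-diphenyl butanebis(thioate) F9, from succinyl chloride and 17, is enolised once with (c-C6H11)2BCl/Et3N and added to 15. In the bis-thioester aldol adduct F10 the C8 hydroxyl closes onto the C12 thioester on work-up or on brief contact with silica gel, releasing 17 and giving 21.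

**Step 12.** The likely failures are saturation of the vinyl group by the silane on palladium, deactivation of the catalyst by thiolate, and elimination of the sensitive aldehyde on the support. Fallback, from 21 back to 22: a reduction–oxidation pair replaces the partial reduction. NaBH4 in THF/EtOH at 0 °C reduces the thioester, but not the lactone or the isobutyrate, to the C6 primary alcohol F11. Dess–Martin periodinane/NaHCO3 then gives 22.

**Step 6.** The likely failure is insufficient facial bias of the achiral boronate toward 11, since the trans γ-substituent works against the Felkin preference, together with slow addition that lets 11 oligomerise. Fallback, from 7 back to 12: reagent control is added to substrate control. The dienyllithium 8, made from 7 as in step 5, is trapped with ClCH2B(OiPr)2 to give diisopropyl [(2E,4Z)-dienylmethyl]boronate F12. This is transesterified with diisopropyl (S,S)-tartrate to the tartrate allylboronate F13. Its addition to 11 in toluene at −78 °C over 4 Å sieves is the matched pairing for the anti adduct 12.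

## Further compounds

F1 | step 10 | 9-O-(4-methoxybenzyl) ether of 12 | CC1(C)OC[C@H](O1)[C@H](OCc1ccc(OC)cc1)[C@@](C)(C=C)/C=C(/C)CO[Si](c1ccccc1)(c1ccccc1)C(C)(C)C
F2 | step 10 | α-(4-methoxybenzyloxy) C8 aldehyde | O=C[C@H](OCc1ccc(OC)cc1)[C@@](C)(C=C)/C=C(/C)CO[Si](c1ccccc1)(c1ccccc1)C(C)(C)C
F3 | step 10 | anti,anti aldol adduct, 9-O-(4-methoxybenzyl) series | COC(=O)C[C@@H](C(=O)Sc1ccccc1)[C@H](O)[C@H](OCc1ccc(OC)cc1)[C@@](C)(C=C)/C=C(/C)CO[Si](c1ccccc1)(c1ccccc1)C(C)(C)C
F4 | step 10 | cis-lactone S-phenyl thioester, 9-O-(4-methoxybenzyl) series | O=C(Sc1ccccc1)[C@@H]1CC(=O)O[C@@H]1[C@H](OCc1ccc(OC)cc1)[C@@](C)(C=C)/C=C(/C)CO[Si](c1ccccc1)(c1ccccc1)C(C)(C)C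
F5 | step 10 | cis-lactone aldehyde, 9-O-(4-methoxybenzyl) series | O=C[C@@H]1CC(=O)O[C@@H]1[C@H](OCc1ccc(OC)cc1)[C@@](C)(C=C)/C=C(/C)CO[Si](c1ccccc1)(c1ccccc1)C(C)(C)C
F6 | step 10 | cyclised 6-hydroxy lactone, 9-O-(4-methoxybenzyl) ether | C=C[C@@]1(C)[C@H](C(=C)CO[Si](c2ccccc2)(c2ccccc2)C(C)(C)C)[C@@H](O)[C@@H]2CC(=O)O[C@@H]2[C@@H]1OCc1ccc(OC)cc1
F7 | step 10 | 6-O-triethylsilyl ether of F6 | C=C[C@@]1(C)[C@H](C(=C)CO[Si](c2ccccc2)(c2ccccc2)C(C)(C)C)[C@@H](O[Si](CC)(CC)CC)[C@@H]2CC(=O)O[C@@H]2[C@@H]1OCc1ccc(OC)cc1
F8 | step 10 | C9 alcohol (6-O-triethylsilyl, 15-O-tert-butyldiphenylsilyl) | C=C[C@@]1(C)[C@H](C(=C)CO[Si](c2ccccc2)(c2ccccc2)C(C)(C)C)[C@@H](O[Si](CC)(CC)CC)[C@@H]2CC(=O)O[C@@H]2[C@@H]1O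
F9 | step 11 | S,S-diphenyl butanebis(thioate) | O=C(CCC(=O)Sc1ccccc1)Sc1ccccc1
F10 | step 11 | anti,anti aldol adduct with S-phenyl thioesters at C6 and C12 | O=C(C[C@@H](C(=O)Sc1ccccc1)[C@H](O)[C@H](OC(=O)C(C)C)[C@@](C)(C=C)/C=C(/C)CO[Si](c1ccccc1)(c1ccccc1)C(C)(C)C)Sc1ccccc1
F11 | step 12 | cis-lactone C6 primary alcohol | OC[C@@H]1CC(=O)O[C@@H]1[C@H](OC(=O)C(C)C)[C@@](C)(C=C)/C=C(/C)CO[Si](c1ccccc1)(c1ccccc1)C(C)(C)C
F12 | step 6 | diisopropyl [(2E,4Z)-6-(tert-butyldiphenylsilyloxy)-3,5-dimethylhexa-2,4-dien-1-yl]boronate | CC(C)OB(C/C=C(\C)/C=C(/C)CO[Si](c1ccccc1)(c1ccccc1)C(C)(C)C)OC(C)C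
F13 | step 6 | (S,S)-diisopropyl tartrate ester of the same allylboronic acid | CC(C)OC(=O)[C@H]1OB(C/C=C(\C)/C=C(/C)CO[Si](c2ccccc2)(c2ccccc2)C(C)(C)C)O[C@@H]1C(=O)OC(C)C
A1 | alternative 1 | 2-(hydroxymethyl)-2-methyl-3-alkenyl-4-silyloxycyclohexanone with C5, C6 and C10 set | OC[C@@]1(C)[C@H](C(=C)CO[Si](C)(C)C(C)(C)C)[C@@H](O[Si](C)(C)C(C)(C)C)CCC1=O
A2 | alternative 1 | (S)-4-(tert-butyldimethylsilyloxy)-2-methylcyclohex-2-en-1-one | CC1=C[C@@H](O[Si](C)(C)C(C)(C)C)CCC1=O
A3 | alternative 2 | target as its 6,15-bis(tert-butyldimethylsilyl) ether | C=C[C@@]1(C)[C@H](C(=C)CO[Si](C)(C)C(C)(C)C)[C@@H](O[Si](C)(C)C(C)(C)C)[C@@H]2C(=C)C(=O)O[C@@H]2[C@@H]1OC(=O)C(C)C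
A4 | alternative 2 | open-chain C8 aldehyde with methyl (Z)-2-(bromomethyl)enoate at C7=C11 | O=C[C@H](OC(=O)C(C)C)[C@@](C)(C=C)[C@H](C(=C)CO[Si](C)(C)C(C)(C)C)[C@@H](O[Si](C)(C)C(C)(C)C)/C=C(\CBr)C(=O)OC
A5 | alternative 3 | target as its 15-(tert-butyldimethylsilyl) ether | C=C[C@@]1(C)[C@H](C(=C)CO[Si](C)(C)C(C)(C)C)[C@@H](O)[C@@H]2C(=C)C(=O)O[C@@H]2[C@@H]1OC(=O)C(C)C
A6 | alternative 3 | open-chain C6 aldehyde tethered to the α-(phenylthiomethyl)butenolide | O=C[C@@H](C(=C)CO[Si](C)(C)C(C)(C)C)[C@](C)(C=C)[C@@H](OC(=O)C(C)C)[C@@H]1C=C(CSc2ccccc2)C(=O)O1
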